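**Assumption:** the SMILES is taken as definitive. In cembrane numbering (C1 = ring CH bearing acrylate carbon C15, C3 = CHOH, C11 = CHOAc, C12 = C(Me)–O–lactone) it reads 1R,3R,11S,12R,4E,7E. This numbering is used throughout.

## Retrosynthetic overview
1. The C3 carbinol comes from CBS reduction of the macrocyclic enone. The enone comes from Nozaki–Hiyama–Kishi closure of C3–C4, so the 14-membered ring is formed last.
2. C8–C9 comes from a B-alkyl Suzuki coupling of a vinyl-bearing ε-lactone with the symmetric linchpin (2E,5E)-2,6-diiodohepta-2,5-diene, which delivers both E-alkenes preformed.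
3. The ε-lactone (formed first) comes from 7-exo opening of an 11,12-epoxide at C12, with inversion, by the C16 acid. The C11–O bond is retained and becomes the acetate.
4. The epoxide comes from Sharpless epoxidation of an E-allylic alcohol, itself made by HWE on the C12 methyl ketone. C9 comes from a Wittig methylenation.
5. C1 and ten of the carbons come from (R)-limonene, by allylic metalation/oxidation and ring-alkene ozonolysis.

## Route

**Step 1**
Reactants: 1, (R)-(+)-limonene
Product: 2, (R)-limonen-10-ol, 2-[(1R)-4-methylcyclohex-3-en-1-yl]prop-2-en-1-ol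
Conditions: n-BuLi, TMEDA, rt, 16 h; B(OMe)3, THF, −78 °C to rt; 30% H2O2, NaOH, 0 °C
Reagents that add atoms: hydrogen peroxide, OO
Why: Allylic metalation removes an isopropenyl CH3 proton to give a symmetric allyllithium, and borylation/oxidation gives the primary allylic alcohol (C16–OH) without touching the C1 stereocentre.

**Step 2**
Reactants: 2
Product: 3, TBDPS ether of 2
Conditions: TBDPSCl, imidazole, DMF, rt
Reagents that add atoms: TBDPSCl, CC(C)(C)[Si](Cl)(c1ccccc1)c1ccccc1
Why: Silyl ether formation; TBDPS is chosen because it survives the acidic acetalisation in step 4 and all basic or reducing steps up to step 10.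

**Step 3**
Reactants: 3
Product: 4, (3R)-3-[3-(TBDPS-oxy)prop-1-en-2-yl]-6-oxoheptanal (C3 aldehyde, C12 methyl ketone)
Conditions: O3 (1 equiv, Sudan Red end-point), CH2Cl2, −78 °C; PPh3
Reagents that add atoms: ozone, [O-][O+]=O
Why: Chemoselective ozonolysis cleaves the electron-rich trisubstituted ring alkene faster than the inductively deactivated 1,1-disubstituted allyl silyl ether alkene.

**Step 4**
Reactants: 4
Product: 5, (5R)-5-[3-(TBDPS-oxy)prop-1-en-2-yl]-6-(1,3-dioxolan-2-yl)hexan-2-one
Conditions: ethylene glycol (1.5 equiv), PPTS (cat.), benzene, reflux, Dean–Stark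
Reagents that add atoms: ethylene glycol, OCCO
Why: Chemoselective acetalisation (aldehyde much faster than methyl ketone); the cyclic acetal is chosen so that it survives the acid-catalysed step 12.

**Step 5**
Reactants: 5
Product: 6, ethyl (2E,6R)-6-[3-(TBDPS-oxy)prop-1-en-2-yl]-7-(1,3-dioxolan-2-yl)-3-methylhept-2-enoate
Conditions: (EtO)2P(O)CH2CO2Et, NaH, THF, 0 °C to rt; remove the minor Z isomer by chromatography (here or at 7)
Reagents that add atoms: triethyl phosphonoacetate, CCOC(=O)CP(=O)(OCC)OCC
Why: Horner–Wadsworth–Emmons olefination of the methyl ketone adds C11 and C10 and favours the E-enoate (about 5:1).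

**Step 6**
Reactants: 6
Product: 7, the (2E,6R)-allylic alcohol (C10–OH, 11E-alkene)
Conditions: DIBAL-H (2.3 equiv), CH2Cl2, −78 °C
Reagents that add atoms: none
Why: 1,2-Reduction of the enoate; the acetal and silyl ether are inert at −78 °C.

**Step 7**
Reactants: 7
Product: 8, the (2S,3S)-2,3-epoxy alcohol (11S,12S)
Conditions: Ti(OiPr)4 (10 mol %), L-(+)-DET (12 mol %), TBHP, 4 Å MS, CH2Cl2, −20 °C
Reagents that add atoms: tert-butyl hydroperoxide, CC(C)(C)OO
Why: Katsuki–Sharpless epoxidation is reagent-controlled, and L-(+)-DET gives the (2S,3S)-epoxide as it does with geraniol; this sets C11 (final) and C12 (inverted in step 12) and leaves the other alkene, which has no free allylic OH, untouched.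

**Step 8**
Reactants: 8
Product: 9, the epoxy aldehyde (same geometry; CIP label at C11 becomes R)
Conditions: SO3·pyridine, DMSO, iPr2NEt, CH2Cl2, 0 °C
Reagents that add atoms: none
Why: Parikh–Doering oxidation is mild and leaves both the epoxide and its configuration intact.

**Step 9**
Reactants: 9
Product: 10, the vinyl epoxide (3S,4S,7R)-3,4-epoxy-4-methyl-7-[3-(TBDPS-oxy)prop-1-en-2-yl]-8-(1,3-dioxolan-2-yl)oct-1-ene
Conditions: Ph3PCH3Br, KHMDS, THF, −78 to 0 °C
Reagents that add atoms: methyltriphenylphosphonium bromide, C[P+](c1ccccc1)(c1ccccc1)c1ccccc1.[Br-]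
Why: Wittig methylenation adds C9 and creates the terminal alkene needed for the Suzuki union.

**Step 10**
Reactants: 10
Product: 11, (3R,6S,7S)-3-(1,3-dioxolan-2-ylmethyl)-6,7-epoxy-6-methyl-2-methylidenenon-8-en-1-ol
Conditions: TBAF, THF, 0 °C to rt
Reagents that add atoms: none
Why: Fluoride desilylation; the epoxide and acetal are stable to TBAF.

**Step 11**
Reactants: 11
Product: 12, the corresponding 2-methylidene carboxylic acid (C16 acid)
Conditions: TEMPO (cat.), NaClO2, NaOCl (cat.), MeCN/pH 6.7 phosphate buffer, 35 °C
Reagents that add atoms: sodium chlorite, [Na+].[O-]Cl=O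
Why: TEMPO/chlorite oxidation takes the alcohol through the enal to the acid at near-neutral pH, which spares the epoxide and the acetal.

**Step 12**
Reactants: 12
Product: 13, (1S)-1-[(2R,5R)-5-(1,3-dioxolan-2-ylmethyl)-2-methyl-6-methylidene-7-oxooxepan-2-yl]prop-2-en-1-yl acetate
Conditions: CSA (10 mol %), CH2Cl2 (0.01 M), 0 °C; then Et3N, Ac2O, DMAP, rt (one pot)
Reagents that add atoms: acetic anhydride, CC(=O)OC(C)=O
Why: Acid-catalysed 7-exo-tet epoxide opening by the carboxylic acid occurs at the tertiary C12 with inversion (12S to 12R) and leaves C11–O intact (11S), and the freed C11–OH is acetylated in situ.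

**Step 13**
Reactants: 14, 1-propynylmagnesium bromide; 15, 1-bromobut-2-yne
Product: 16, hepta-2,5-diyne
Conditions: CuCl (5 mol %), THF, 0 to 50 °C
Reagents that add atoms: none (both partners are numbered reactants)
Why: Cu-catalysed propargylic substitution is the standard synthesis of skipped diynes.

**Step 14**
Reactants: 16
Product: 17, (2E,5E)-2,6-diiodohepta-2,5-diene
Conditions: Cp2Zr(H)Cl (3 equiv), THF, rt to 45 °C, dark; I2, −20 °C
Reagents that add atoms: iodine, II
Why: In the double syn-hydrozirconation, excess Zr–H equilibrates Zr onto the less hindered methyl-bearing carbon, and iodinolysis with retention gives both E-2-iodoalkenes (I trans to the central CH2).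

**Step 15**
Reactants: 13; 17 (4 equiv, excess recovered)
Product: 18, (1S,4E,7E)-1-[(2R,5R)-5-(1,3-dioxolan-2-ylmethyl)-2-methyl-6-methylidene-7-oxooxepan-2-yl]-8-iodo-4-methylnona-4,7-dien-1-yl acetate
Conditions: 9-BBN, THF, rt; then 17, PdCl2(dppf) (10 mol %), AsPh3, Cs2CO3, DMF/H2O, rt
Reagents that add atoms: none (9-BBN supplies only H)
Why: In this B-alkyl Suzuki–Miyaura coupling, 9-BBN adds to the only electron-rich terminal alkene (the acrylate is deactivated), the coupling retains alkene geometry, and excess symmetric diiodide enforces mono-coupling.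

**Step 16**
Reactants: 18
Product: 19, the C3 aldehyde (2-oxoethyl in place of dioxolanylmethyl)
Conditions: TESOTf, 2,6-lutidine, CH2Cl2, 0 °C; then H2O
Reagents that add atoms: water, O
Why: Near-neutral cleavage of the aldehyde acetal via a lutidinium intermediate spares the acetate, the tertiary lactone, the vinyl iodide and the skipped diene.

**Step 17**
Reactants: 19
Product: 20, the macrocyclic allylic alcohol as a C3 epimer mixture (1R,11S,12R,4E,7E)
Conditions: CrCl2 (10 equiv), NiCl2 (1 wt %), DMSO/THF, 2 mM, slow addition, rt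
Reagents that add atoms: none
Why: The Nozaki–Hiyama–Kishi macrocyclisation is aldehyde-selective, tolerates the esters and the acrylate, and retains vinyl iodide geometry; no C3 selectivity is required at this stage.

**Step 18**
Reactants: 20
Product: 21, the macrocyclic C3 enone
Conditions: Dess–Martin periodinane, NaHCO3, CH2Cl2, 0 °C
Reagents that add atoms: none
Why: Buffered Dess–Martin oxidation converges both epimers while avoiding isomerisation of the skipped diene into conjugation.

**Step 19**
Reactants: 21
Product: 22, the target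
Conditions: (S)-Me-CBS (1 equiv), catecholborane, toluene, −78 °C
Reagents that add atoms: none
Why: In the Corey–Bakshi–Shibata reduction the α-methyl alkenyl group acts as the large substituent and C2H2 as the small one, so (S)-CBS gives the 3R alcohol by 1,2-reduction and leaves the lactone, the acetate and all the alkenes untouched.

## Compound list
1 | (R)-(+)-limonene | CC1=CC[C@@H](CC1)C(C)=C | starting material
2 | (R)-limonen-10-ol | CC1=CC[C@@H](CC1)C(=C)CO | intermediate
3 | TBDPS ether of 2 | CC1=CC[C@@H](CC1)C(=C)CO[Si](c1ccccc1)(c1ccccc1)C(C)(C)C | intermediate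
4 | (3R)-keto aldehyde | CC(=O)CC[C@H](CC=O)C(=C)CO[Si](c1ccccc1)(c1ccccc1)C(C)(C)C | intermediate
5 | (5R)-keto dioxolane | CC(=O)CC[C@H](CC1OCCO1)C(=C)CO[Si](c1ccccc1)(c1ccccc1)C(C)(C)C | intermediate
6 | (2E,6R)-enoate | CCOC(=O)/C=C(\C)CC[C@H](CC1OCCO1)C(=C)CO[Si](c1ccccc1)(c1ccccc1)C(C)(C)C | intermediate
7 | (2E,6R)-allylic alcohol | OC/C=C(\C)CC[C@H](CC1OCCO1)C(=C)CO[Si](c1ccccc1)(c1ccccc1)C(C)(C)C | intermediate
8 | (2S,3S)-epoxy alcohol | OC[C@@H]1O[C@@]1(C)CC[C@H](CC1OCCO1)C(=C)CO[Si](c1ccccc1)(c1ccccc1)C(C)(C)C | intermediate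
9 | epoxy aldehyde | O=C[C@@H]1O[C@@]1(C)CC[C@H](CC1OCCO1)C(=C)CO[Si](c1ccccc1)(c1ccccc1)C(C)(C)C | intermediate
10 | vinyl epoxide | C=C[C@@H]1O[C@@]1(C)CC[C@H](CC1OCCO1)C(=C)CO[Si](c1ccccc1)(c1ccccc1)C(C)(C)C | intermediate
11 | vinyl epoxide allylic alcohol | C=C[C@@H]1O[C@@]1(C)CC[C@H](CC1OCCO1)C(=C)CO | intermediate
12 | epoxy acid | C=C[C@@H]1O[C@@]1(C)CC[C@H](CC1OCCO1)C(=C)C(=O)O | intermediate
13 | α-methylene-ε-lactone allylic acetate | C=C1C(=O)O[C@]([C@@H](OC(C)=O)C=C)(C)CC[C@@H]1CC1OCCO1 | intermediate
14 | 1-propynylmagnesium bromide | CC#C[Mg]Br | starting material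
15 | 1-bromobut-2-yne | CC#CCBr | starting material
16 | hepta-2,5-diyne | CC#CCC#CC | intermediate
17 | (2E,5E)-2,6-diiodohepta-2,5-diene | I/C(C)=C/C/C=C(\C)I | intermediate
18 | Suzuki product (vinyl iodide, dioxolane) | C=C1C(=O)O[C@]([C@@H](OC(C)=O)CC/C(C)=C/C/C=C(\C)I)(C)CC[C@@H]1CC1OCCO1 | intermediate
19 | iodo aldehyde | C=C1C(=O)O[C@]([C@@H](OC(C)=O)CC/C(C)=C/C/C=C(\C)I)(C)CC[C@@H]1CC=O | intermediate
20 | macrocyclic alcohol, C3 epimers | C=C1C(=O)O[C@]2(C)CC[C@@H]1CC(O)/C(C)=C/C/C=C(\C)CC[C@@H]2OC(C)=O | intermediate
21 | macrocyclic enone | C=C1C(=O)O[C@]2(C)CC[C@@H]1CC(=O)/C(C)=C/C/C=C(\C)CC[C@@H]2OC(C)=O | intermediate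
22 | target | C=C1C(=O)O[C@]2(C)CC[C@@H]1C[C@@H](O)/C(C)=C/C/C=C(\C)CC[C@@H]2OC(C)=O | target

## Counts
Total steps: 19. Longest linear sequence: 17 (steps 1–12 and 15–19, from (R)-limonene).

## Three steps most likely to fail
1. **Step 12, the 7-exo epoxy-acid lactonisation.**
   - Risks: hydride shift to the vinyl ketone, attack at the allylic C11, and partial SN1 scrambling at C12.
   - Fallback: form the acyl–O bond instead of the C12–O bond. Use D-(−)-DET to make the (11R,12R)-epoxide, then open the vinyl epoxide intermolecularly with acetate at the allylic C11 with inversion. This gives the 11S acetate and the 12R tertiary alcohol directly. The ε-lactone is then closed by MNBA (Shiina) lactonisation of the seco-acid.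
2. **Step 15, hydroboration and mono-Suzuki coupling next to the α-methylene lactone.**
   - Risks: borane or base attack on the acrylate, and double coupling.
   - Fallback: mask the Michael acceptor. Add PhSH/Et3N to 13, carry the β-phenylthio lactone through steps 15–19, and regenerate the exocyclic methylene at the end by sulfoxide formation and syn-elimination.
3. **Step 17, the NHK macrocyclisation (and the CBS reduction on a conformationally biased macrocycle in step 19).**
   - Risks: oligomerisation, and substrate bias opposing the reagent at C3.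
   - Fallback: reverse the order of the two unions. Unmask the aldehyde of 13 and run the NHK intermolecularly with excess 17. Oxidise and carry out the (S)-CBS reduction on the acyclic enone, where reagent control is reliable. Then close the 14-membered ring at C8–C9 by intramolecular B-alkyl Suzuki coupling under high dilution.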